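**Retrosynthetic overview**

1. Numbering: ring C1 (angelate), C2, C3 (Me), C4 (OH), C5, C6 (side chain); chain C7 (Me), C8, C9 (OAc), C10=C11. The strategy rests on the 1,4-placement of the C1 and C4 oxygens across C2–C3 of the single cyclohexane ring; no polar bond pairs these two oxygens, so C1–C2 is made reductively.
2. Target ⇐ C4 ketone 23 (ketone reduction, acetate, angelate) ⇐ ring closure C1–C2 (the only ring, formed in step 12) by cathodic coupling of the C1 aldehyde with the CH2 terminus of the C4 isopropenyl ketone in keto-aldehyde 21.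
3. 21 is a γ-keto aldehyde with a single CH2 (C5) between C6 and C4. A conjugate addition of the aldehyde to a vinyl ketone would put two CH2 groups there and lead to a seven-membered ring, so C6–C5 is made by Evans alkylation with methyl bromoacetate, and C4–C3 by isopropenyl Grignard addition to the derived lactol and double Swern oxidation.
4. Chain C6–C11 ⇐ methyl hydrogen (R)-3-methylglutarate: acid arm → Weinreb amide → isobutenyl ketone → CBS reduction (C9); ester arm → acyl oxazolidinone (C1).

Key step: step 12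

Remark: methyl hydrogen (R)-3-methylglutarate (the desymmetrised half-ester of 3-methylglutaric anhydride) is taken as a commercial single enantiomer. The allylic C9–O group ionises easily, so nothing more acidic than pyridinium tosylate (brief cold pH 4 work-up in step 5 excepted) is used after step 3.

**Route**

Step 1
Reactants: 1 methyl hydrogen (R)-3-methylglutarate
Product: 3 methyl (3R)-5-[methoxy(methyl)amino]-3-methyl-5-oxopentanoate, via acyl imidazolide 2 (not isolated)
Conditions: 1,1'-carbonyldiimidazole, CH2Cl2, 23 °C; then MeNHOMe·HCl, 23 °C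
Reagents that add atoms: N,O-dimethylhydroxylamine hydrochloride, CNOC.Cl
Why: Amide coupling through the acyl imidazolide activates only the free acid arm, which fixes this arm as the future C8–C9 end and the ester arm as the future C6–C1 end, without touching the C7 stereocentre.

Step 2
Reactants: 3 methyl (3R)-5-[methoxy(methyl)amino]-3-methyl-5-oxopentanoate; 4 1-bromo-2-methylprop-1-ene
Product: 6 methyl (3R)-3,7-dimethyl-5-oxooct-6-enoate, via Grignard reagent 5 (not isolated)
Conditions: 4, Mg, THF, reflux; then 3, THF, −78 → −20 °C; aq NH4Cl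
Reagents that add atoms: none
Why: Weinreb ketone synthesis: the N-methoxy-N-methylamide reacts with the alkenyl Grignard reagent faster than the methyl ester at low temperature and stops at the ketone stage, giving the β,β-dimethyl enone without over-addition.

Step 3
Reactants: 6 methyl (3R)-3,7-dimethyl-5-oxooct-6-enoate
Product: 7 methyl (3R,5R)-5-hydroxy-3,7-dimethyloct-6-enoate
Conditions: (S)-2-methyl-CBS-oxazaborolidine (0.2 equiv), catecholborane, toluene, −78 °C
Reagents that add atoms: none
Why: Corey–Bakshi–Shibata reduction: with the alkenyl group as the large and the CH2 chain as the small ketone substituent, the (S)-catalyst should deliver hydride to the face that gives the 5R allylic alcohol (C9 of the target) under catalyst control, and catecholborane at −78 °C touches neither the alkene nor the ester.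

Step 4
Reactants: 7 methyl (3R,5R)-5-hydroxy-3,7-dimethyloct-6-enoate
Product: 8 methyl (3R,5R)-5-[(tert-butyldimethylsilyl)oxy]-3,7-dimethyloct-6-enoate
Conditions: TBSCl, imidazole, DMF, 23 °C
Reagents that add atoms: tert-butyldimethylsilyl chloride, CC(C)(C)[Si](C)(C)Cl
Why: Standard silylation of the secondary allylic alcohol, done on the crude alcohol so that the δ-hydroxy ester cannot lactonise, gives an ether that survives the bases, hydrides and Grignard reagents of steps 5–13.

Step 5
Reactants: 8 methyl (3R,5R)-5-[(tert-butyldimethylsilyl)oxy]-3,7-dimethyloct-6-enoate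
Product: 9 (3R,5R)-5-[(tert-butyldimethylsilyl)oxy]-3,7-dimethyloct-6-enoic acid
Conditions: LiOH, THF/MeOH/H2O, 23 °C; 1 M HCl to pH 4, 0 °C
Reagents that add atoms: lithium hydroxide, [Li+].[OH-]
Why: Saponification of an unhindered methyl ester with no epimerisable α-centre; the silyl ether is stable to LiOH and to a brief cold acidification to pH 4.

Step 6
Reactants: 9 (3R,5R)-5-[(tert-butyldimethylsilyl)oxy]-3,7-dimethyloct-6-enoic acid; 10 (S)-4-benzyl-1,3-oxazolidin-2-one
Product: 12 (4S)-4-benzyl-3-[(3R,5R)-5-[(tert-butyldimethylsilyl)oxy]-3,7-dimethyloct-6-enoyl]-1,3-oxazolidin-2-one, via mixed pivalic anhydride 11 (not isolated)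
Conditions: t-BuCOCl, Et3N, THF, −20 °C; then 10, LiCl, 23 °C
Reagents that add atoms: none
Why: N-Acylation of the Evans auxiliary through the mixed pivalic anhydride, which is attacked at the less hindered acyl group by the LiCl-activated oxazolidinone.

Step 7
Reactants: 12 (4S)-4-benzyl-3-[(3R,5R)-5-[(tert-butyldimethylsilyl)oxy]-3,7-dimethyloct-6-enoyl]-1,3-oxazolidin-2-one; 13 methyl bromoacetate
Product: 15 methyl (3S,4R,6R)-3-{[(4S)-4-benzyl-2-oxo-1,3-oxazolidin-3-yl]carbonyl}-6-[(tert-butyldimethylsilyl)oxy]-4,8-dimethylnon-7-enoate, via sodium enolate 14 (not isolated)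
Conditions: NaN(SiMe3)2, THF, −78 °C; then 13, −78 → −40 °C
Reagents that add atoms: none
Why: Evans asymmetric alkylation: the chelated (Z)-sodium enolate is alkylated by the reactive α-bromo ester on the face opposite the benzyl group, which sets C6 as S under auxiliary control (overriding the adjacent C7 methyl group) and installs C5 and C4 with exactly one CH2 between C6 and C4.

Step 8
Reactants: 15 methyl (3S,4R,6R)-3-{[(4S)-4-benzyl-2-oxo-1,3-oxazolidin-3-yl]carbonyl}-6-[(tert-butyldimethylsilyl)oxy]-4,8-dimethylnon-7-enoate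
Product: 17 (4S)-4-[(2R,4R)-4-[(tert-butyldimethylsilyl)oxy]-6-methylhept-5-en-2-yl]oxolan-2-one, via hydroxy ester 16 (not isolated)
Conditions: NaBH4, THF/H2O (4:1), 0 → 23 °C; then pyridinium tosylate (cat.), CH2Cl2, 23 °C
Reagents that add atoms: none
Why: Reductive removal of the auxiliary: NaBH4 in wet THF reduces the activated imide carbonyl (C1) to the primary alcohol but not the methyl ester, and the γ-hydroxy ester then lactonises, so C1 (alcohol level) and C4 (acid level) are differentiated in one operation.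

Step 9
Reactants: 17 (4S)-4-[(2R,4R)-4-[(tert-butyldimethylsilyl)oxy]-6-methylhept-5-en-2-yl]oxolan-2-one
Product: 18 (4S)-4-[(2R,4R)-4-[(tert-butyldimethylsilyl)oxy]-6-methylhept-5-en-2-yl]oxolan-2-ol (anomer mixture)
Conditions: i-Bu2AlH (1.1 equiv), CH2Cl2, −78 °C; aq potassium sodium tartrate
Reagents that add atoms: none
Why: Partial reduction of a γ-lactone to the lactol, which stops at the stable aluminium hemiacetal at −78 °C and brings C4 to the aldehyde level.

Step 10
Reactants: 18 (4S)-4-[(2R,4R)-4-[(tert-butyldimethylsilyl)oxy]-6-methylhept-5-en-2-yl]oxolan-2-ol; 19 isopropenylmagnesium bromide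
Product: 20 (2S)-2-[(2R,4R)-4-[(tert-butyldimethylsilyl)oxy]-6-methylhept-5-en-2-yl]-5-methylhex-5-ene-1,4-diol (both C4 epimers)
Conditions: 19 (3 equiv), THF, 0 → 23 °C; aq NH4Cl
Reagents that add atoms: none
Why: Grignard addition to the open hydroxy-aldehyde form of the lactol (one equivalent is used up as base) forms the C4–C3 bond; the C4 configuration does not matter because this carbon is oxidised in the next step.

Step 11
Reactants: 20 (2S)-2-[(2R,4R)-4-[(tert-butyldimethylsilyl)oxy]-6-methylhept-5-en-2-yl]-5-methylhex-5-ene-1,4-diol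
Product: 21 (2S)-2-[(2R,4R)-4-[(tert-butyldimethylsilyl)oxy]-6-methylhept-5-en-2-yl]-5-methyl-4-oxohex-5-enal
Conditions: (COCl)2, DMSO, CH2Cl2, −78 °C; i-Pr2NEt, −78 → −30 °C; pH 7 buffer
Reagents that add atoms: none
Why: Double Swern oxidation: both hydroxyls of the 1,4-diol are activated as alkoxysulfonium salts before base is added, so no lactol or lactone can form, and the cold hindered-amine elimination should leave the C6 centre (α to the new aldehyde) intact; the keto-aldehyde is used at once.

Step 12
Reactants: 21 (2S)-2-[(2R,4R)-4-[(tert-butyldimethylsilyl)oxy]-6-methylhept-5-en-2-yl]-5-methyl-4-oxohex-5-enal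
Product: 23 (2S,4R,5S)-4-hydroxy-2-methyl-5-[(2R,4R)-4-[(tert-butyldimethylsilyl)oxy]-6-methylhept-5-en-2-yl]cyclohexan-1-one, via C3-epimeric ketone 22 (not isolated)
Conditions: divided cell (glass frit), reticulated vitreous carbon cathode, Pt anode, 0.1 M Et4NOTs in DMF, 2,6-di-tert-butyl-4-methylphenol (3 equiv), 5 mM 21, constant current 2 mA cm−2, 2.2 F mol−1, 0 °C, Ar; then crude, DBU (0.2 equiv), CH2Cl2, 23 °C
Reagents that add atoms: none
Why: The conjugated isopropenyl ketone is the most easily reduced group; its radical anion, with spin and charge at the terminal C2, adds to the C1 aldehyde carbon, and a second electron plus two protons from the hindered phenol give the C1 alcohol and, through the C3–C4 enolate, the C4 ketone. The closest known reaction type is the electroreductive cyclisation of aldehydes and ketones onto tethered enoates, enones and unsaturated nitriles, whose chemical counterpart is the SmI2 ketyl–olefin cyclisation. The six-membered ring closes by 6-exo-trig attack on the aldehyde C=O (6-endo-trig with respect to C2=C3); the five-ring alternative through C3 would be a polarity-mismatched attack at the substituted α-carbon. C1 is set by the existing C6 centre through a chair-like transition state with the C7 side chain and the developing C1–O bond both equatorial (trans), and C3 is set thermodynamically, DBU equilibration of the α-methyl ketone placing the methyl group equatorial and cis to C1–OH. The step needs reduction of the enone alone and ring closure faster than β-protonation, hydrodimerisation or enolisation at C6: the isolated C10=C11 alkene, the silyl ether and the aldehyde are not reduced at the enone potential, high dilution disfavours dimerisation, and the phenol (whose phenoxide is neither a Michael donor nor a strong base) buffers the catholyte.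

Step 13
Reactants: 23 (2S,4R,5S)-4-hydroxy-2-methyl-5-[(2R,4R)-4-[(tert-butyldimethylsilyl)oxy]-6-methylhept-5-en-2-yl]cyclohexan-1-one; 24 angelic acid
Product: 26 (1R,2S,5S)-2-[(2R,4R)-4-[(tert-butyldimethylsilyl)oxy]-6-methylhept-5-en-2-yl]-5-methyl-4-oxocyclohexyl (2Z)-2-methylbut-2-enoate, via mixed anhydride 25 (not isolated)
Conditions: 24, 2,4,6-trichlorobenzoyl chloride, Et3N, toluene, 23 °C; then 23, 75 °C
Reagents that add atoms: none
Why: Yamaguchi esterification run without DMAP, the usual way to acylate a secondary alcohol with angelic acid, because the absence of a nucleophilic catalyst avoids Z-to-E isomerisation to the tiglate; the C1 stereocentre is retained and the equatorial C3 methyl is already the stable epimer.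

Step 14
Reactants: 26 (1R,2S,5S)-2-[(2R,4R)-4-[(tert-butyldimethylsilyl)oxy]-6-methylhept-5-en-2-yl]-5-methyl-4-oxocyclohexyl (2Z)-2-methylbut-2-enoate
Product: 27 (1R,2S,5S)-2-[(2R,4R)-4-hydroxy-6-methylhept-5-en-2-yl]-5-methyl-4-oxocyclohexyl (2Z)-2-methylbut-2-enoate
Conditions: Bu4NF, AcOH (1:1), THF, 0 → 23 °C
Reagents that add atoms: none
Why: Fluoride desilylation buffered with acetic acid is close to neutral, so the angelate, the α-methyl ketone and the ionisable allylic alcohol are not disturbed.

Step 15
Reactants: 27 (1R,2S,5S)-2-[(2R,4R)-4-hydroxy-6-methylhept-5-en-2-yl]-5-methyl-4-oxocyclohexyl (2Z)-2-methylbut-2-enoate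
Product: 28 (1R,2S,5S)-2-[(2R,4R)-4-acetoxy-6-methylhept-5-en-2-yl]-5-methyl-4-oxocyclohexyl (2Z)-2-methylbut-2-enoate
Conditions: Ac2O, pyridine, DMAP (cat.), CH2Cl2, 0 °C
Reagents that add atoms: acetic anhydride, CC(=O)OC(C)=O
Why: Standard acetylation of the only free hydroxyl, with retention at C9, done before the ketone reduction so that the C4 hydroxyl never competes.

Step 16
Reactants: 28 (1R,2S,5S)-2-[(2R,4R)-4-acetoxy-6-methylhept-5-en-2-yl]-5-methyl-4-oxocyclohexyl (2Z)-2-methylbut-2-enoate
Product: 29 (1R,2S,4R,5S)-2-[(2R,4R)-4-acetoxy-6-methylhept-5-en-2-yl]-4-hydroxy-5-methylcyclohexyl (2Z)-2-methylbut-2-enoate (target, CNP0237033.1)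
Conditions: LiBH(s-Bu)3 (1.1 equiv), THF, −78 °C; aq NH4Cl
Reagents that add atoms: none
Why: Reduction with a bulky trialkylborohydride: hydride approaches the C4 ketone along the equatorial trajectory of the chair that carries C1–O, C3–Me and the C6 chain equatorial, giving the axial 4R alcohol cis to the C3 methyl group, and at −78 °C with one equivalent the acetate and the hindered angelate should survive.

**Compound list**

1 | methyl hydrogen (R)-3-methylglutarate [(3R)-5-methoxy-3-methyl-5-oxopentanoic acid] | OC(=O)C[C@@H](C)CC(=O)OC | starting material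
2 | methyl (3R)-5-(imidazol-1-yl)-3-methyl-5-oxopentanoate (acyl imidazolide) | O=C(C[C@@H](C)CC(=O)OC)n1ccnc1 | intermediate
3 | methyl (3R)-5-[methoxy(methyl)amino]-3-methyl-5-oxopentanoate | CON(C)C(=O)C[C@@H](C)CC(=O)OC | intermediate
4 | 1-bromo-2-methylprop-1-ene | CC(C)=CBr | starting material
5 | (2-methylprop-1-en-1-yl)magnesium bromide | CC(C)=C[Mg]Br | intermediate
6 | methyl (3R)-3,7-dimethyl-5-oxooct-6-enoate | COC(=O)C[C@H](C)CC(=O)C=C(C)C | intermediate
7 | methyl (3R,5R)-5-hydroxy-3,7-dimethyloct-6-enoate | COC(=O)C[C@H](C)C[C@@H](O)C=C(C)C | intermediate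
8 | methyl (3R,5R)-5-[(tert-butyldimethylsilyl)oxy]-3,7-dimethyloct-6-enoate | COC(=O)C[C@H](C)C[C@@H](O[Si](C)(C)C(C)(C)C)C=C(C)C | intermediate
9 | (3R,5R)-5-[(tert-butyldimethylsilyl)oxy]-3,7-dimethyloct-6-enoic acid | OC(=O)C[C@H](C)C[C@@H](O[Si](C)(C)C(C)(C)C)C=C(C)C | intermediate
10 | (S)-4-benzyl-1,3-oxazolidin-2-one | O=C1N[C@@H](Cc2ccccc2)CO1 | starting material
11 | (3R,5R)-5-[(tert-butyldimethylsilyl)oxy]-3,7-dimethyloct-6-enoic pivalic anhydride | CC(C)(C)C(=O)OC(=O)C[C@H](C)C[C@@H](O[Si](C)(C)C(C)(C)C)C=C(C)C | intermediate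
12 | (4S)-4-benzyl-3-[(3R,5R)-5-[(tert-butyldimethylsilyl)oxy]-3,7-dimethyloct-6-enoyl]-1,3-oxazolidin-2-one | O=C1OC[C@H](Cc2ccccc2)N1C(=O)C[C@H](C)C[C@@H](O[Si](C)(C)C(C)(C)C)C=C(C)C | intermediate
13 | methyl bromoacetate | COC(=O)CBr | starting material
14 | sodium (Z)-enolate of 12 | [Na+].[O-]/C(=C\[C@H](C)C[C@@H](O[Si](C)(C)C(C)(C)C)C=C(C)C)N1C(=O)OC[C@@H]1Cc1ccccc1 | intermediate
15 | methyl (3S,4R,6R)-3-{[(4S)-4-benzyl-2-oxo-1,3-oxazolidin-3-yl]carbonyl}-6-[(tert-butyldimethylsilyl)oxy]-4,8-dimethylnon-7-enoate | O=C1OC[C@H](Cc2ccccc2)N1C(=O)[C@@H](CC(=O)OC)[C@H](C)C[C@@H](O[Si](C)(C)C(C)(C)C)C=C(C)C | intermediate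
16 | methyl (3S,4R,6R)-6-[(tert-butyldimethylsilyl)oxy]-3-(hydroxymethyl)-4,8-dimethylnon-7-enoate | COC(=O)C[C@H](CO)[C@H](C)C[C@@H](O[Si](C)(C)C(C)(C)C)C=C(C)C | intermediate
17 | (4S)-4-[(2R,4R)-4-[(tert-butyldimethylsilyl)oxy]-6-methylhept-5-en-2-yl]oxolan-2-one | O=C1C[C@H](CO1)[C@H](C)C[C@@H](O[Si](C)(C)C(C)(C)C)C=C(C)C | intermediate
18 | (4S)-4-[(2R,4R)-4-[(tert-butyldimethylsilyl)oxy]-6-methylhept-5-en-2-yl]oxolan-2-ol (anomers) | OC1C[C@H](CO1)[C@H](C)C[C@@H](O[Si](C)(C)C(C)(C)C)C=C(C)C | intermediate
19 | isopropenylmagnesium bromide | CC(=C)[Mg]Br | starting material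
20 | (2S)-2-[(2R,4R)-4-[(tert-butyldimethylsilyl)oxy]-6-methylhept-5-en-2-yl]-5-methylhex-5-ene-1,4-diol (C4 epimers) | OC[C@@H](CC(O)C(C)=C)[C@H](C)C[C@@H](O[Si](C)(C)C(C)(C)C)C=C(C)C | intermediate
21 | (2S)-2-[(2R,4R)-4-[(tert-butyldimethylsilyl)oxy]-6-methylhept-5-en-2-yl]-5-methyl-4-oxohex-5-enal | O=C[C@@H](CC(=O)C(C)=C)[C@H](C)C[C@@H](O[Si](C)(C)C(C)(C)C)C=C(C)C | intermediate
22 | (4R,5S)-4-hydroxy-2-methyl-5-[(2R,4R)-4-[(tert-butyldimethylsilyl)oxy]-6-methylhept-5-en-2-yl]cyclohexan-1-one, mixture of epimers at the methyl-bearing carbon (C3 of the route numbering) | O[C@@H]1CC(C)C(=O)C[C@H]1[C@H](C)C[C@@H](O[Si](C)(C)C(C)(C)C)C=C(C)C | intermediate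
23 | (2S,4R,5S)-4-hydroxy-2-methyl-5-[(2R,4R)-4-[(tert-butyldimethylsilyl)oxy]-6-methylhept-5-en-2-yl]cyclohexan-1-one | O[C@@H]1C[C@H](C)C(=O)C[C@H]1[C@H](C)C[C@@H](O[Si](C)(C)C(C)(C)C)C=C(C)C | intermediate
24 | angelic acid [(2Z)-2-methylbut-2-enoic acid] | C/C=C(/C)C(O)=O | starting material
25 | angelic 2,4,6-trichlorobenzoic anhydride | C/C=C(/C)C(=O)OC(=O)c1c(Cl)cc(Cl)cc1Cl | intermediate
26 | (1R,2S,5S)-2-[(2R,4R)-4-[(tert-butyldimethylsilyl)oxy]-6-methylhept-5-en-2-yl]-5-methyl-4-oxocyclohexyl (2Z)-2-methylbut-2-enoate | C/C=C(/C)C(=O)O[C@@H]1C[C@H](C)C(=O)C[C@H]1[C@H](C)C[C@@H](O[Si](C)(C)C(C)(C)C)C=C(C)C | intermediate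
27 | (1R,2S,5S)-2-[(2R,4R)-4-hydroxy-6-methylhept-5-en-2-yl]-5-methyl-4-oxocyclohexyl (2Z)-2-methylbut-2-enoate | C/C=C(/C)C(=O)O[C@@H]1C[C@H](C)C(=O)C[C@H]1[C@H](C)C[C@@H](O)C=C(C)C | intermediate
28 | (1R,2S,5S)-2-[(2R,4R)-4-acetoxy-6-methylhept-5-en-2-yl]-5-methyl-4-oxocyclohexyl (2Z)-2-methylbut-2-enoate | C/C=C(/C)C(=O)O[C@@H]1C[C@H](C)C(=O)C[C@H]1[C@H](C)C[C@@H](OC(C)=O)C=C(C)C | intermediate
29 | (1R,2S,4R,5S)-2-[(2R,4R)-4-acetoxy-6-methylhept-5-en-2-yl]-4-hydroxy-5-methylcyclohexyl (2Z)-2-methylbut-2-enoate | C/C=C(/C)C(=O)O[C@@H]1C[C@H](C)[C@H](O)C[C@H]1[C@H](C)C[C@H](C=C(C)C)OC(C)=O | target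

**Step count and risk**

Total step count: 16. Longest linear sequence: 16 steps (from 1).

Steps most likely to fail:

Step 12. The enone radical anion may be protonated at C2 and reduced further to the saturated isopropyl ketone before it cyclises, it may hydrodimerise, the reduced enolate may close onto C1 through C3 in an aldol sense, or the facial selectivity at C1 may be poor. The fallback sets out from 21 and replaces the electrode by a stoichiometric homogeneous reductant that forms the aldehyde ketyl first: SmI2 (2.5 equiv) with HMPA and t-BuOH in THF at −78 °C, a ketyl–olefin cyclisation in which the samarium-bound ketyl adds to the enone terminus C2 and the samarium enolate is protonated. After the same DBU equilibration the route is rejoined at 23; no new compound is made (F0).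

Step 13. Acylation of the hindered secondary C1 alcohol by the mixed anhydride may be slow, and on forcing the angelate may isomerise to the tiglate. The fallback sets out from 23 and builds the Z-alkene on the ester instead of transferring it. Esterification (N,N'-dicyclohexylcarbodiimide, cat. DMAP, CH2Cl2) with 2-[bis(2,2,2-trifluoroethoxy)phosphoryl]propanoic acid should give (1R,2S,5S)-2-[(2R,4R)-4-[(tert-butyldimethylsilyl)oxy]-6-methylhept-5-en-2-yl]-5-methyl-4-oxocyclohexyl 2-[bis(2,2,2-trifluoroethoxy)phosphoryl]propanoate F1. Still–Gennari olefination of F1 with acetaldehyde (KN(SiMe3)2, 18-crown-6, THF, −78 °C; the phosphonate is far more acidic than the ketone) should give the Z-enoate and rejoin the route at 26.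

Step 3. The two ketone substituents (a β,β-disubstituted alkenyl group and a primary alkyl chain) may not be differentiated well enough by the oxazaborolidine, giving incomplete selectivity at C9. The fallback sets out from 1 and makes the C9–C10 bond under catalyst control instead of reducing a ketone. Selective reduction of the acid with BH3·SMe2 (THF, 0 °C) should give methyl (3R)-5-hydroxy-3-methylpentanoate F2. Oxidation (SO3·pyridine, DMSO, i-Pr2NEt) should give methyl (3R)-3-methyl-5-oxopentanoate F3. Asymmetric Nozaki–Hiyama–Kishi coupling of F3 with bromide 4 (CrCl2, NiCl2 cat., the chiral sulfonamide ligand enantiomer that gives the 5R alcohol, Et3N, THF) then rejoins the route at 7.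

**Further compounds**

F0 | step 12 | none | none
F1 | step 13 | (1R,2S,5S)-2-[(2R,4R)-4-[(tert-butyldimethylsilyl)oxy]-6-methylhept-5-en-2-yl]-5-methyl-4-oxocyclohexyl 2-[bis(2,2,2-trifluoroethoxy)phosphoryl]propanoate | CC(C(=O)O[C@@H]1C[C@H](C)C(=O)C[C@H]1[C@H](C)C[C@@H](O[Si](C)(C)C(C)(C)C)C=C(C)C)P(=O)(OCC(F)(F)F)OCC(F)(F)F
F2 | step 3 | methyl (3R)-5-hydroxy-3-methylpentanoate | OCC[C@@H](C)CC(=O)OC
F3 | step 3 | methyl (3R)-3-methyl-5-oxopentanoate | O=CC[C@@H](C)CC(=O)OC
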